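**Plan**
- Retrosynthesis: the acetate is taken back to a silyl ether, then the ring bond C3–C4 of the cyclohexa-2,5-dienone is cut to give an open-chain bis(β-methoxyvinyl) ketone. Next come the C1–C6 bond (acetylide + enal), the C4–C5 bond (ethynyl + aldehyde), the C2–allyl bond (carbomagnesiation) and the Cα–Cβ bond of the side chain (aldol).
- Enabling feature: the C1 carbonyl is flanked by two vinyl units (C2=C3 and C5=C6), and C4 is the γ-carbon of the vinylogous ester C5(OMe)=C6–C1=O. Removing C4–H therefore gives a 3-oxidohexatriene C4=C5–C6=C1(O–)–C2=C3 whose termini are C4 and C3.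
- Forward: syn-aldol, aldehyde, propargylic methyl ether (fragment A); allyl-carbomagnesiation/iodination, iodoenal (fragment B); union to the ynone; double methoxide addition; then the only ring is closed by 6π-electrocyclization and loss of methoxide; finally silyl to acetyl.
- Stereochemistry: Cβ and Cα come from the auxiliary-controlled syn-aldol; C4 is set in the ring closure by 1,3-allylic strain from Cα.

Key step: step 11

Remarks on the chemistry: ring atoms are numbered C1 (carbonyl), C2 (allyl-bearing), C3 (ring CH), C4 (quaternary C–OMe), C5 (C–OMe, sp2), C6 (CH); Cα is the CH–CH3 on C4 and Cβ the benzylic CH–O. Compound 1 is taken as a catalogue compound (otherwise one N-propanoylation of (R)-4-benzyl-1,3-thiazolidine-2-thione). The C4 epimers and alkene isomers of 7, 8 and 15–17 are all used, because C4 is planarised in step 11.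

**Step 1**
Reactants: 1 (R)-4-benzyl-3-propanoyl-1,3-thiazolidine-2-thione; 2 3,4-dimethoxybenzaldehyde
Product: 4 (R)-4-benzyl-3-[(2R,3R)-3-(3,4-dimethoxyphenyl)-3-hydroxy-2-methylpropanoyl]-1,3-thiazolidine-2-thione, via chlorotitanium enolate 3 (not isolated)
Conditions: TiCl4, i-Pr2NEt, N-methyl-2-pyrrolidinone, CH2Cl2, 0 °C; then 2, 0 °C
Reagents that add atoms: none
Why: Evans-type syn-aldol of the (Z)-titanium enolate of an N-acyl thiazolidinethione through a non-chelated chair transition state; the benzyl group of the auxiliary shields one enolate face, which should set Cα and Cβ as R,R (syn).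

**Step 2**
Reactants: 4
Product: 5 (R)-4-benzyl-3-[(2R,3R)-3-(tert-butyldimethylsilyloxy)-3-(3,4-dimethoxyphenyl)-2-methylpropanoyl]-1,3-thiazolidine-2-thione
Conditions: TBSOTf, 2,6-lutidine, CH2Cl2, 0 °C
Reagents that add atoms: tert-butyldimethylsilyl trifluoromethanesulfonate, CC(C)(C)[Si](C)(C)OS(=O)(=O)C(F)(F)F
Why: Silylation of a secondary alcohol with a silyl triflate and a hindered base; no stereocentre is touched and retro-aldol is blocked.

**Step 3**
Reactants: 5
Product: 6 (2R,3R)-3-(tert-butyldimethylsilyloxy)-3-(3,4-dimethoxyphenyl)-2-methylpropanal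
Conditions: i-Bu2AlH, CH2Cl2, –78 °C
Reagents that add atoms: none
Why: Direct reductive cleavage of an N-acyl thiazolidinethione to the aldehyde; the tetrahedral aluminium adduct collapses only on work-up, so over-reduction and epimerisation at Cα should be avoided at –78 °C.

**Step 4**
Reactants: 6
Product: 7 (4S,5R)-5-(tert-butyldimethylsilyloxy)-5-(3,4-dimethoxyphenyl)-4-methylpent-1-yn-3-ol (mixture of C-3 epimers)
Conditions: HC≡CMgBr, THF, –78 → 0 °C
Reagents that add atoms: ethynylmagnesium bromide, C#C[Mg]Br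
Why: 1,2-Addition of an alkynyl Grignard reagent to an aldehyde; the new carbinol carbon (future C4) is planarised later, so both epimers serve.

**Step 5**
Reactants: 7
Product: 8 tert-butyl{[(1R,2S)-1-(3,4-dimethoxyphenyl)-3-methoxy-2-methylpent-4-yn-1-yl]oxy}dimethylsilane (mixture of C-3 epimers)
Conditions: Me3OBF4, 1,8-bis(dimethylamino)naphthalene, CH2Cl2, 0 °C → rt
Reagents that add atoms: trimethyloxonium tetrafluoroborate, C[O+](C)C.F[B-](F)(F)F
Why: Meerwein O-methylation under non-basic conditions etherifies the propargylic alcohol without the 1,5-silyl shift that an alkoxide would permit.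

**Step 6**
Reactants: 9 prop-2-yn-1-ol; 10 allylmagnesium bromide
Product: 12 (Z)-2-(iodomethylidene)pent-4-en-1-ol, via vinylmagnesium chelate 11 (not isolated)
Conditions: 10 (3 equiv), CuBr·SMe2 (10 mol%), Et2O, –10 °C → rt; then I2, THF, –78 → 0 °C
Reagents that add atoms: iodine, II
Why: Hydroxyl-directed anti-carbomagnesiation of the propargylic alkoxide puts allyl on C2 and magnesium on C3 cis to CH2O (five-membered chelate); iodinolysis with retention should give the Z vinyl iodide.

**Step 7**
Reactants: 12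
Product: 13 (Z)-2-(iodomethylidene)pent-4-enal
Conditions: MnO2, CH2Cl2, rt
Reagents that add atoms: none
Why: Selective neutral oxidation of an allylic alcohol with activated MnO2, mild enough to keep the Z iodoalkene.

**Step 8**
Reactants: 8; 13
Product: 15 (1Z,7S,8R)-8-(tert-butyldimethylsilyloxy)-8-(3,4-dimethoxyphenyl)-1-iodo-6-methoxy-7-methyl-2-(prop-2-en-1-yl)oct-1-en-4-yn-3-ol (C-3/C-6 epimer mixture), via lithium acetylide 14 (not isolated)
Conditions: n-BuLi, THF, –78 °C; then 13, –78 °C; then H2O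
Reagents that add atoms: none
Why: 1,2-Addition of a lithium acetylide to an enal, which at –78 °C should outrun attack at the β-iodo carbon.

**Step 9**
Reactants: 15
Product: 16 (1Z,7S,8R)-8-(tert-butyldimethylsilyloxy)-8-(3,4-dimethoxyphenyl)-1-iodo-6-methoxy-7-methyl-2-(prop-2-en-1-yl)oct-1-en-4-yn-3-one (C-6 epimer mixture)
Conditions: Dess–Martin periodinane, NaHCO3, CH2Cl2, 0 °C
Reagents that add atoms: none
Why: Dess–Martin oxidation of a doubly activated secondary alcohol to the cross-conjugated ynone under buffered conditions.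

**Step 10**
Reactants: 16
Product: 17 (1E,4E,7S,8R)-8-(tert-butyldimethylsilyloxy)-8-(3,4-dimethoxyphenyl)-1,5,6-trimethoxy-7-methyl-2-(prop-2-en-1-yl)octa-1,4-dien-3-one (C-6 epimer mixture)
Conditions: NaOMe, MeOH–THF, –20 → 0 °C, anhydrous
Reagents that add atoms: sodium methoxide, C[O-].[Na+]; methanol, CO
Why: Oxa-Michael addition of methoxide to the ynone (at C5) and vinylic substitution of iodide by addition–elimination (at C3) give both β-methoxyvinyl units; reversible addition should place each methoxy group trans to the carbonyl.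

**Step 11**
Reactants: 17
Product: 20 (4R)-4-[(1R,2R)-1-(tert-butyldimethylsilyloxy)-1-(3,4-dimethoxyphenyl)propan-2-yl]-4,5-dimethoxy-2-(prop-2-en-1-yl)cyclohexa-2,5-dien-1-one, via potassium trienolate 18 (not isolated), via potassium cyclohexadienolate 19 (not isolated)
Conditions: KN(SiMe3)2 (1.1 equiv), THF, –78 → 0 °C; then pH 7 buffer
Reagents that add atoms: none
Why: Proposed new method: KN(SiMe3)2 removes the only acidic proton of 17 (C4–H, γ to the vinylogous ester C5(OMe)=C6–C1=O) to give trienolate 18, a 3-oxidohexatriene C4=C5–C6=C1(O–)–C2=C3. This closes the six-membered carbocycle, the only ring formed, by thermal disrotatory 6π-electrocyclization (C3–C4 bond), and enolate 19 then expels methoxide from C3 (E1cB) to give the cross-conjugated dienone irreversibly. The closest known reaction type is the oxyanion-accelerated 6π-electrocyclization of 3-oxidotrienes formed by ring opening of 1-vinylcyclobutenolates, which runs below room temperature; new here are the entry by γ-deprotonation and the terminating β-elimination. The new stereocentre C4 is controlled by Cα: 1,3-allylic strain holds Cα–H in the plane of the C4=C5 bond, so C3 should bond to the face bearing CH3, anti to the bulky CH(OSiR3)Ar branch, which gives 4R. The step needs the U-shaped trienolate (C5 and C2 cis on the C6=C1 enolate bond); proton exchange with HN(SiMe3)2 interconverts the trienolate isomers and only the U-shaped one is drained by ring closure. Competing paths are shut because no other proton is enolisable, closure through C6 would give a four-membered ring, the C3 methoxy group sits outside (trans to C1) and the Cβ oxygen is silylated so it cannot add to C5.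

**Step 12**
Reactants: 20
Product: 21 (4R)-4-[(1R,2R)-1-(3,4-dimethoxyphenyl)-1-hydroxypropan-2-yl]-4,5-dimethoxy-2-(prop-2-en-1-yl)cyclohexa-2,5-dien-1-one
Conditions: HF·pyridine, pyridine, THF, 0 °C → rt
Reagents that add atoms: none
Why: Fluoride cleavage of the Si–O bond under buffered, weakly acidic conditions that should leave the quinol methyl ether and the vinylogous ester intact.

**Step 13**
Reactants: 21
Product: 22 (1R,2R)-1-(3,4-dimethoxyphenyl)-2-[(1R)-1,2-dimethoxy-4-oxo-5-(prop-2-en-1-yl)cyclohexa-2,5-dien-1-yl]propyl acetate (CNP0159267.1)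
Conditions: Ac2O, pyridine, DMAP (cat.), CH2Cl2, 0 °C
Reagents that add atoms: acetic anhydride, CC(=O)OC(C)=O
Why: DMAP-catalysed acylation of the secondary benzylic alcohol; fast acyl transfer should outrun any addition of the hydroxyl to C5, and no stereocentre is touched.

**Compound list**
1 | (R)-4-benzyl-3-propanoyl-1,3-thiazolidine-2-thione | CCC(=O)N1[C@H](Cc2ccccc2)CSC1=S | starting material
2 | 3,4-dimethoxybenzaldehyde | COc1ccc(C=O)cc1OC | starting material
3 | trichlorotitanium (Z)-enolate of 1 | C/C=C(\O[Ti](Cl)(Cl)Cl)N1[C@H](Cc2ccccc2)CSC1=S | intermediate (not isolated)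
4 | (R)-4-benzyl-3-[(2R,3R)-3-(3,4-dimethoxyphenyl)-3-hydroxy-2-methylpropanoyl]-1,3-thiazolidine-2-thione | O=C([C@H](C)[C@@H](O)c1ccc(OC)c(OC)c1)N1[C@H](Cc2ccccc2)CSC1=S | intermediate
5 | (R)-4-benzyl-3-[(2R,3R)-3-(tert-butyldimethylsilyloxy)-3-(3,4-dimethoxyphenyl)-2-methylpropanoyl]-1,3-thiazolidine-2-thione | O=C([C@H](C)[C@@H](O[Si](C)(C)C(C)(C)C)c1ccc(OC)c(OC)c1)N1[C@H](Cc2ccccc2)CSC1=S | intermediate
6 | (2R,3R)-3-(tert-butyldimethylsilyloxy)-3-(3,4-dimethoxyphenyl)-2-methylpropanal | O=C[C@H](C)[C@@H](O[Si](C)(C)C(C)(C)C)c1ccc(OC)c(OC)c1 | intermediate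
7 | (4S,5R)-5-(tert-butyldimethylsilyloxy)-5-(3,4-dimethoxyphenyl)-4-methylpent-1-yn-3-ol, C-3 epimers | C#CC(O)[C@H](C)[C@@H](O[Si](C)(C)C(C)(C)C)c1ccc(OC)c(OC)c1 | intermediate
8 | tert-butyl{[(1R,2S)-1-(3,4-dimethoxyphenyl)-3-methoxy-2-methylpent-4-yn-1-yl]oxy}dimethylsilane, C-3 epimers | C#CC(OC)[C@H](C)[C@@H](O[Si](C)(C)C(C)(C)C)c1ccc(OC)c(OC)c1 | intermediate
9 | prop-2-yn-1-ol | C#CCO | starting material
10 | allylmagnesium bromide | C=CC[Mg]Br | starting material
11 | (Z)-vinylmagnesium bromide / bromomagnesium alkoxide chelate | C=CC/C(=C/[Mg]Br)CO[Mg]Br | intermediate (not isolated)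
12 | (Z)-2-(iodomethylidene)pent-4-en-1-ol | C=CC/C(=C/I)CO | intermediate
13 | (Z)-2-(iodomethylidene)pent-4-enal | C=CC/C(=C/I)C=O | intermediate
14 | lithium acetylide of 8 | [Li]C#CC(OC)[C@H](C)[C@@H](O[Si](C)(C)C(C)(C)C)c1ccc(OC)c(OC)c1 | intermediate (not isolated)
15 | (1Z,7S,8R)-8-(tert-butyldimethylsilyloxy)-8-(3,4-dimethoxyphenyl)-1-iodo-6-methoxy-7-methyl-2-(prop-2-en-1-yl)oct-1-en-4-yn-3-ol, C-3/C-6 epimers | C=CC/C(=C/I)C(O)C#CC(OC)[C@H](C)[C@@H](O[Si](C)(C)C(C)(C)C)c1ccc(OC)c(OC)c1 | intermediate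
16 | (1Z,7S,8R)-8-(tert-butyldimethylsilyloxy)-8-(3,4-dimethoxyphenyl)-1-iodo-6-methoxy-7-methyl-2-(prop-2-en-1-yl)oct-1-en-4-yn-3-one, C-6 epimers | C=CC/C(=C/I)C(=O)C#CC(OC)[C@H](C)[C@@H](O[Si](C)(C)C(C)(C)C)c1ccc(OC)c(OC)c1 | intermediate
17 | (1E,4E,7S,8R)-8-(tert-butyldimethylsilyloxy)-8-(3,4-dimethoxyphenyl)-1,5,6-trimethoxy-7-methyl-2-(prop-2-en-1-yl)octa-1,4-dien-3-one, C-6 epimers | C=CC/C(=C\OC)C(=O)/C=C(/OC)C(OC)[C@H](C)[C@@H](O[Si](C)(C)C(C)(C)C)c1ccc(OC)c(OC)c1 | intermediate
18 | potassium trienolate of 17 (U-shaped isomer) | C=CC/C(=C\OC)C(\[O-])=C/C(OC)=C(OC)[C@H](C)[C@@H](O[Si](C)(C)C(C)(C)C)c1ccc(OC)c(OC)c1.[K+] | intermediate (not isolated)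
19 | potassium 3,4,5-trimethoxycyclohexa-1,5-dien-1-olate (ring closed, C3 methoxy still present) | C=CCC1=C([O-])C=C(OC)[C@](OC)([C@H](C)[C@@H](O[Si](C)(C)C(C)(C)C)c2ccc(OC)c(OC)c2)C1OC.[K+] | intermediate (not isolated)
20 | (4R)-4-[(1R,2R)-1-(tert-butyldimethylsilyloxy)-1-(3,4-dimethoxyphenyl)propan-2-yl]-4,5-dimethoxy-2-(prop-2-en-1-yl)cyclohexa-2,5-dien-1-one | C=CCC1=C[C@@](OC)([C@H](C)[C@@H](O[Si](C)(C)C(C)(C)C)c2ccc(OC)c(OC)c2)C(OC)=CC1=O | intermediate
21 | (4R)-4-[(1R,2R)-1-(3,4-dimethoxyphenyl)-1-hydroxypropan-2-yl]-4,5-dimethoxy-2-(prop-2-en-1-yl)cyclohexa-2,5-dien-1-one | C=CCC1=C[C@@](OC)([C@H](C)[C@@H](O)c2ccc(OC)c(OC)c2)C(OC)=CC1=O | intermediate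
22 | (1R,2R)-1-(3,4-dimethoxyphenyl)-2-[(1R)-1,2-dimethoxy-4-oxo-5-(prop-2-en-1-yl)cyclohexa-2,5-dien-1-yl]propyl acetate | C=CCC1=C[C@@](OC)([C@H](C)[C@@H](OC(C)=O)c2ccc(OC)c(OC)c2)C(OC)=CC1=O | target

**Count and risks**
Total steps: 13. Longest linear sequence: 11 (steps 1–5 and 8–13).

Most likely to fail:

1. Step 11. The trienolate may fail to reach the U-shaped geometry or may close too slowly at the fully substituted C4 terminus, so that decomposition or amide attack at C3 competes; facial selectivity at C4 may also be low. Fallback, from 16 back to 20: Me3P-catalysed addition of methanol to the ynone only (MeOH, Me3P 5 mol%, CH2Cl2, 0 °C) should give (1Z,4E,7S,8R)-8-(tert-butyldimethylsilyloxy)-8-(3,4-dimethoxyphenyl)-1-iodo-5,6-dimethoxy-7-methyl-2-(prop-2-en-1-yl)octa-1,4-dien-3-one F1 with the vinyl iodide kept. The C3–C4 bond is then made by the known palladium-catalysed intramolecular alkenylation of an enolate (Pd(PPh3)4, PhOK, THF, 60 °C): zerovalent palladium inserts into the C3–I bond, which is already cis to C1, the γ-carbon of the dienolate binds palladium, and reductive elimination gives 20.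

2. Step 10. Methoxide may add twice to the ynone, start the ring closure prematurely, or, if water is present, close the bis(methoxyvinyl) ketone to a 4-pyranone. Fallback, from 8 back to 17, without iodide or vinylic substitution: commercial methyl pent-4-enoate is formylated and O-methylated (NaH, HCO2Me; then Me2SO4) to methyl (E)-2-(methoxymethylidene)pent-4-enoate F2. This is converted (MeNHOMe·HCl, i-PrMgCl, THF, –20 °C) into (E)-N-methoxy-2-(methoxymethylidene)-N-methylpent-4-enamide F3. Acetylide 14 (from 8, n-BuLi) is acylated by F3 to give (1E,7S,8R)-8-(tert-butyldimethylsilyloxy)-8-(3,4-dimethoxyphenyl)-1,6-dimethoxy-7-methyl-2-(prop-2-en-1-yl)oct-1-en-4-yn-3-one F4, and Me3P-catalysed addition of methanol to F4 gives 17.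

3. Step 12. Once unmasked, the Cβ hydroxyl may add to C5 and expel methanol (closure to a furan-fused enone), or ionisation at the benzylic carbon may erode its configuration. Fallback, from 20 directly to 22: one-flask acylative cleavage of the silyl ether (Ac2O, Cu(OTf)2 5 mol%, CH2Cl2, 0 °C), a known direct silyl-to-acetyl exchange in which the free alcohol never meets base; no new compound is made.

**Further compounds**
F1 | step 11 | (1Z,4E,7S,8R)-8-(tert-butyldimethylsilyloxy)-8-(3,4-dimethoxyphenyl)-1-iodo-5,6-dimethoxy-7-methyl-2-(prop-2-en-1-yl)octa-1,4-dien-3-one | C=CC/C(=C/I)C(=O)/C=C(/OC)C(OC)[C@H](C)[C@@H](O[Si](C)(C)C(C)(C)C)c1ccc(OC)c(OC)c1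
F2 | step 10 | methyl (E)-2-(methoxymethylidene)pent-4-enoate | C=CC/C(=C\OC)C(=O)OC
F3 | step 10 | (E)-N-methoxy-2-(methoxymethylidene)-N-methylpent-4-enamide | C=CC/C(=C\OC)C(=O)N(C)OC
F4 | step 10 | (1E,7S,8R)-8-(tert-butyldimethylsilyloxy)-8-(3,4-dimethoxyphenyl)-1,6-dimethoxy-7-methyl-2-(prop-2-en-1-yl)oct-1-en-4-yn-3-one | C=CC/C(=C\OC)C(=O)C#CC(OC)[C@H](C)[C@@H](O[Si](C)(C)C(C)(C)C)c1ccc(OC)c(OC)c1
F0 | step 12 | none | none
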